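## Retrosynthetic overview

1. Target 21 comes from its 7-O-benzyl ether 20 by hydrogenolysis.
2. 20 comes from the seco-diol 17 in one flask: DDQ turns the free guaiacyl unit (ring A) into its p-quinone methide, the γ-hydroxyl traps it as a lariciresinol-type tetrahydrofuran, and acid re-ionises this for Friedel–Crafts closure onto ring B (sets C1).
3. 17 comes from bis-imide 16 by LiAlH4; 16 comes from oxidative 8–8′ coupling of the enolates of two 3-arylpropanoyl (R)-oxazolidinones, 13 and 10 (sets C2 and C3).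
4. 13 comes from dihydroferulic acid 11; 10 comes from 2,3,4-trihydroxybenzaldehyde 1 and Meldrum's acid 4.
5. Ring order: both benzene rings are bought; the transient tetrahydrofuran forms first and is converted in the same flask into the only new carbocycle, the cyclohexane ring of the tetralin.

Assumption: the SMILES is read as the all-trans (1R,2S,3S) isomer in tetralin numbering (aryl at C1, CH2OH at C2 and C3, OMe at C5 and C6, OH at C7); equivalents are planned values, and nothing here has been run.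

## Route

Step 1
Reactants: 1 2,3,4-trihydroxybenzaldehyde
Product: 3 4-(benzyloxy)-2,3-dimethoxybenzaldehyde, via 4-O-benzyl catechol aldehyde 2 (not isolated)
Conditions: BnBr (1.05 equiv), NaHCO3, NaI (cat.), DMF, 40 °C; then MeI (3 equiv), K2CO3, 40 °C
Reagents that add atoms: benzyl bromide BrCc1ccccc1; iodomethane CI
Why: Williamson etherification in which NaHCO3 ionises only the most acidic 4-OH (para to CHO; the 2-OH is chelated to the aldehyde), so benzylation is regioselective, and K2CO3/MeI then methylates the two remaining phenols.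

Step 2
Reactants: 3 4-(benzyloxy)-2,3-dimethoxybenzaldehyde; 4 Meldrum's acid (2,2-dimethyl-1,3-dioxane-4,6-dione)
Product: 7 3-[4-(benzyloxy)-2,3-dimethoxyphenyl]propanoic acid, via arylidene Meldrum's acid 5 (not isolated), via benzyl Meldrum's acid 6 (not isolated)
Conditions: HCO2H–Et3N (5:2), rt → 100 °C
Reagents that add atoms: none
Why: Reductive Knoevenagel homologation (condensation, formate transfer hydrogenation of the alkylidene, then ring opening and decarboxylation at 100 °C); no Pd/H2 is used, so the benzyl ether survives.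

Step 3
Reactants: 7 3-[4-(benzyloxy)-2,3-dimethoxyphenyl]propanoic acid; 8 (R)-4-benzyl-1,3-oxazolidin-2-one
Product: 10 (R)-4-benzyl-3-{3-[4-(benzyloxy)-2,3-dimethoxyphenyl]propanoyl}-1,3-oxazolidin-2-one, via mixed pivalic anhydride 9 (not isolated)
Conditions: PivCl, Et3N, THF, −20 °C; then 8, LiCl, −20 °C → rt
Reagents that add atoms: none
Why: Mixed-anhydride N-acylation of the oxazolidinone under LiCl/Et3N soft deprotonation, with attack at the unhindered carbonyl of the anhydride.

Step 4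
Reactants: 11 3-(4-hydroxy-3-methoxyphenyl)propanoic acid (dihydroferulic acid); 8 (R)-4-benzyl-1,3-oxazolidin-2-one
Product: 13 (R)-4-benzyl-3-{3-[3-methoxy-4-(pivaloyloxy)phenyl]propanoyl}-1,3-oxazolidin-2-one, via aryl pivalate mixed anhydride 12 (not isolated)
Conditions: PivCl (2.3 equiv), Et3N (4 equiv), THF, −20 → 0 °C (11 added slowly to the acyl chloride); then 8, LiCl, 0 °C → rt
Reagents that add atoms: pivaloyl chloride CC(C)(C)C(=O)Cl
Why: One reagent does both jobs, O-pivaloylation of the phenol and carboxyl activation as the mixed anhydride, and the oxazolidinone then attacks only the anhydride (mixed-anhydride N-acylation), leaving a hindered aryl ester that tolerates the amide base of step 5 and is cleaved by hydride in step 6.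

Step 5
Reactants: 13 (R)-4-benzyl-3-{3-[3-methoxy-4-(pivaloyloxy)phenyl]propanoyl}-1,3-oxazolidin-2-one (3 equiv); 10 (R)-4-benzyl-3-{3-[4-(benzyloxy)-2,3-dimethoxyphenyl]propanoyl}-1,3-oxazolidin-2-one (1 equiv)
Product: 16 (2S,3S)-1,4-bis[(4R)-4-benzyl-2-oxo-1,3-oxazolidin-3-yl]-2-[4-(benzyloxy)-2,3-dimethoxybenzyl]-3-[3-methoxy-4-(pivaloyloxy)benzyl]butane-1,4-dione, via lithium enolate 14 (not isolated), via lithium enolate 15 (not isolated)
Conditions: LiN(iPr)2 (1.05 equiv per imide), THF, −78 °C; then Cu(O2CCH(Et)Bu)2 (1.1 equiv per enolate), −78 °C → rt; SiO2 chromatography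
Reagents that add atoms: none
Why: Oxidative enolate coupling: divalent copper oxidises the chelated Z-enolates by one electron and the two α-carbons join, each on the face anti to the benzyl group of its own (R)-auxiliary, which gives (S,S) by matched double stereodifferentiation; the cross-coupling is statistical, so cheap 13 is used in excess and the homodimers are removed on silica (any remainder separates after step 6, where the three diols carry two, one and no free phenol).

Step 6
Reactants: 16 the (2S,3S)-bis-imide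
Product: 17 (2S,3S)-2-[4-(benzyloxy)-2,3-dimethoxybenzyl]-3-(4-hydroxy-3-methoxybenzyl)butane-1,4-diol
Conditions: LiAlH4 (6 equiv), THF, 0 °C → rt; aq potassium sodium tartrate work-up
Reagents that add atoms: none
Why: Hydride reduction of both N-acyl oxazolidinones to primary alcohols with release of the auxiliary and concurrent reductive cleavage of the aryl pivalate; the two stereocentres are not enolised, so (S,S) is retained, and only ring A now carries a free phenol.

Step 7
Reactants: 17 the (2S,3S)-diol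
Product: 20 [(1R,2S,3S)-7-(benzyloxy)-1-(4-hydroxy-3-methoxyphenyl)-5,6-dimethoxy-1,2,3,4-tetrahydronaphthalene-2,3-diyl]dimethanol, via quinone methide 18 (not isolated), via tetrahydrofuran 19 (not isolated)
Conditions: DDQ (1.0 equiv), CH2Cl2, 0 °C; then TFA (10 equiv), 0 °C → rt; aq NaHCO3–MeOH work-up
Reagents that add atoms: none
Why: DDQ dehydrogenates only the free p-alkylguaiacol to its p-quinone methide (ring B is blocked as the benzyl ether), the γ-hydroxyl traps it by oxa-1,6-addition as the lariciresinol-type tetrahydrofuran, and TFA re-ionises that p-hydroxybenzylic ether so that ring B closes by intramolecular Friedel–Crafts alkylation at its only free ortho carbon (para to an OMe) through a chair-like transition state with the aryl group equatorial, setting C1 as R, trans to C2 (the lariciresinol-to-isolariciresinol isomerisation run from the C–H stage).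

Step 8
Reactants: 20 the 7-O-benzyl cyclolignan
Product: 21 (1R,2S,3S)-1-(4-hydroxy-3-methoxyphenyl)-2,3-bis(hydroxymethyl)-5,6-dimethoxy-1,2,3,4-tetrahydronaphthalen-7-ol (target)
Conditions: H2 (1 atm), Pd/C (10%), MeOH–EtOAc, rt
Reagents that add atoms: none
Why: Hydrogenolysis of the aryl benzyl ether; the C1–aryl bonds are C–C bonds and are not cleaved, and no stereocentre is touched.

## Compound list

1 | 2,3,4-trihydroxybenzaldehyde | O=Cc1ccc(O)c(O)c1O | starting material
2 | 4-(benzyloxy)-2,3-dihydroxybenzaldehyde | O=Cc1ccc(OCc2ccccc2)c(O)c1O | intermediate (not isolated)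
3 | 4-(benzyloxy)-2,3-dimethoxybenzaldehyde | O=Cc1ccc(OCc2ccccc2)c(OC)c1OC | intermediate
4 | Meldrum's acid (2,2-dimethyl-1,3-dioxane-4,6-dione) | CC1(C)OC(=O)CC(=O)O1 | starting material
5 | 5-[4-(benzyloxy)-2,3-dimethoxybenzylidene]-2,2-dimethyl-1,3-dioxane-4,6-dione | CC1(C)OC(=O)C(=Cc2ccc(OCc3ccccc3)c(OC)c2OC)C(=O)O1 | intermediate (not isolated)
6 | 5-[4-(benzyloxy)-2,3-dimethoxybenzyl]-2,2-dimethyl-1,3-dioxane-4,6-dione | CC1(C)OC(=O)C(Cc2ccc(OCc3ccccc3)c(OC)c2OC)C(=O)O1 | intermediate (not isolated)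
7 | 3-[4-(benzyloxy)-2,3-dimethoxyphenyl]propanoic acid | OC(=O)CCc1ccc(OCc2ccccc2)c(OC)c1OC | intermediate
8 | (R)-4-benzyl-1,3-oxazolidin-2-one | O=C1N[C@H](Cc2ccccc2)CO1 | starting material
9 | 3-[4-(benzyloxy)-2,3-dimethoxyphenyl]propanoic pivalic anhydride | CC(C)(C)C(=O)OC(=O)CCc1ccc(OCc2ccccc2)c(OC)c1OC | intermediate (not isolated)
10 | (R)-4-benzyl-3-{3-[4-(benzyloxy)-2,3-dimethoxyphenyl]propanoyl}-1,3-oxazolidin-2-one | O=C(CCc1ccc(OCc2ccccc2)c(OC)c1OC)N1C(=O)OC[C@H]1Cc1ccccc1 | intermediate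
11 | 3-(4-hydroxy-3-methoxyphenyl)propanoic acid | OC(=O)CCc1ccc(O)c(OC)c1 | starting material
12 | 3-[3-methoxy-4-(pivaloyloxy)phenyl]propanoic pivalic anhydride | CC(C)(C)C(=O)OC(=O)CCc1ccc(OC(=O)C(C)(C)C)c(OC)c1 | intermediate (not isolated)
13 | (R)-4-benzyl-3-{3-[3-methoxy-4-(pivaloyloxy)phenyl]propanoyl}-1,3-oxazolidin-2-one | CC(C)(C)C(=O)Oc1ccc(CCC(=O)N2C(=O)OC[C@H]2Cc2ccccc2)cc1OC | intermediate
14 | lithium (Z)-enolate of 13 | [Li]O/C(=C\Cc1ccc(OC(=O)C(C)(C)C)c(OC)c1)N1C(=O)OC[C@H]1Cc1ccccc1 | intermediate (not isolated)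
15 | lithium (Z)-enolate of 10 | [Li]O/C(=C\Cc1ccc(OCc2ccccc2)c(OC)c1OC)N1C(=O)OC[C@H]1Cc1ccccc1 | intermediate (not isolated)
16 | (2S,3S)-1,4-bis[(4R)-4-benzyl-2-oxo-1,3-oxazolidin-3-yl]-2-[4-(benzyloxy)-2,3-dimethoxybenzyl]-3-[3-methoxy-4-(pivaloyloxy)benzyl]butane-1,4-dione | O=C(N1C(=O)OC[C@H]1Cc1ccccc1)[C@@H](Cc1ccc(OC(=O)C(C)(C)C)c(OC)c1)[C@H](Cc1ccc(OCc2ccccc2)c(OC)c1OC)C(=O)N1C(=O)OC[C@H]1Cc1ccccc1 | intermediate
17 | (2S,3S)-2-[4-(benzyloxy)-2,3-dimethoxybenzyl]-3-(4-hydroxy-3-methoxybenzyl)butane-1,4-diol | OC[C@@H](Cc1ccc(O)c(OC)c1)[C@H](Cc1ccc(OCc2ccccc2)c(OC)c1OC)CO | intermediate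
18 | 4-[(2S,3S)-3-[4-(benzyloxy)-2,3-dimethoxybenzyl]-4-hydroxy-2-(hydroxymethyl)butylidene]-2-methoxycyclohexa-2,5-dien-1-one | COC1=CC(=C[C@H](CO)[C@@H](CO)Cc2ccc(OCc3ccccc3)c(OC)c2OC)C=CC1=O | intermediate (not isolated)
19 | [(3S,4S)-4-[4-(benzyloxy)-2,3-dimethoxybenzyl]-2-(4-hydroxy-3-methoxyphenyl)oxolan-3-yl]methanol, both C2 epimers (C2 is re-ionised) | OC[C@H]1C(c2ccc(O)c(OC)c2)OC[C@H]1Cc1ccc(OCc2ccccc2)c(OC)c1OC | intermediate (not isolated)
20 | [(1R,2S,3S)-7-(benzyloxy)-1-(4-hydroxy-3-methoxyphenyl)-5,6-dimethoxy-1,2,3,4-tetrahydronaphthalene-2,3-diyl]dimethanol | COc1cc([C@@H]2c3cc(OCc4ccccc4)c(OC)c(OC)c3C[C@H](CO)[C@H]2CO)ccc1O | intermediate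
21 | (1R,2S,3S)-1-(4-hydroxy-3-methoxyphenyl)-2,3-bis(hydroxymethyl)-5,6-dimethoxy-1,2,3,4-tetrahydronaphthalen-7-ol | COc1cc([C@@H]2c3cc(O)c(OC)c(OC)c3C[C@H](CO)[C@H]2CO)ccc1O | target

## Step count and risks

Total steps: 8. Longest linear sequence: 7 (steps 1, 2, 3, 5, 6, 7, 8).

**Step 5 (oxidative cross-coupling).** The hetero-dimer is formed statistically beside both homodimers, a minor meso-type diastereomer may form, and the aryl pivalate must survive the amide base. The fallback sets out from 10 and rejoins at 17, building the 8–8′ unit by two alkylations instead of one oxidative coupling. The sodium enolate of 10 (NaN(SiMe3)2, THF, −78 °C) is alkylated with tert-butyl bromoacetate anti to the auxiliary benzyl group to give tert-butyl (3S)-3-[4-(benzyloxy)-2,3-dimethoxybenzyl]-4-[(4R)-4-benzyl-2-oxo-1,3-oxazolidin-3-yl]-4-oxobutanoate F1. LiBH4 (THF–MeOH, 0 °C) followed by TsOH in toluene gives (4S)-4-[4-(benzyloxy)-2,3-dimethoxybenzyl]dihydrofuran-2(3H)-one F2. Separately, purchased vanillyl alcohol is acylated on the phenol only (PivCl, aq NaOH, CH2Cl2) to 4-(hydroxymethyl)-2-methoxyphenyl pivalate F3 and brominated (PBr3, Et2O, 0 °C) to 4-(bromomethyl)-2-methoxyphenyl pivalate F4. The lithium enolate of F2 (LiN(SiMe3)2, THF, −78 °C) is alkylated with F4 trans to the C4 substituent to give (3S,4S)-4-[4-(benzyloxy)-2,3-dimethoxybenzyl]-3-[3-methoxy-4-(pivaloyloxy)benzyl]dihydrofuran-2(3H)-one F5. LiAlH4 opens the lactone and removes the pivalate to give 17.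

**Step 7 (dehydrogenative cyclisation).** DDQ may over-oxidise the product or attack ring B, the closing carbon of ring B is para to a crowded and therefore weakly donating OMe, and the benzylic cation can lose a proton towards C2. The fallback sets out from 16 and rejoins at 20, closing the ring at the carboxylic acid oxidation level, where the side chains tolerate stronger Lewis acids. LiOH/H2O2 (THF–H2O, 0 °C) removes both auxiliaries and the pivalate to give (2S,3S)-2-[4-(benzyloxy)-2,3-dimethoxybenzyl]-3-(4-hydroxy-3-methoxybenzyl)butanedioic acid F6. DDQ (1.0 equiv, dioxane) and then BF3·OEt2 in CH2Cl2 give (1R,2S,3S)-7-(benzyloxy)-1-(4-hydroxy-3-methoxyphenyl)-5,6-dimethoxy-1,2,3,4-tetrahydronaphthalene-2,3-dicarboxylic acid F7, the all-trans isomer, which is also the thermodynamically preferred one. LiAlH4 in refluxing THF reduces F7 to 20.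

**Step 4 (one-pot pivaloylation and N-acylation).** The free phenol can attack the mixed anhydride and give aryl ester oligomers. The fallback sets out from 11 and rejoins at 13, separating protection from activation. Schotten–Baumann acylation (PivCl, 2 M aq NaOH, 0 °C, then acidification) acylates only the phenoxide and gives 3-[3-methoxy-4-(pivaloyloxy)phenyl]propanoic acid F8. This is isolated and then taken through the ordinary mixed-anhydride acylation of 8 (PivCl, Et3N, THF, −20 °C; then 8, LiCl), passing through 12, to 13.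

## Further compounds

F1 | step 5 | tert-butyl (3S)-3-[4-(benzyloxy)-2,3-dimethoxybenzyl]-4-[(4R)-4-benzyl-2-oxo-1,3-oxazolidin-3-yl]-4-oxobutanoate | CC(C)(C)OC(=O)C[C@H](Cc1ccc(OCc2ccccc2)c(OC)c1OC)C(=O)N1C(=O)OC[C@H]1Cc1ccccc1
F2 | step 5 | (4S)-4-[4-(benzyloxy)-2,3-dimethoxybenzyl]dihydrofuran-2(3H)-one | O=C1C[C@H](Cc2ccc(OCc3ccccc3)c(OC)c2OC)CO1
F3 | step 5 | 4-(hydroxymethyl)-2-methoxyphenyl pivalate | CC(C)(C)C(=O)Oc1ccc(CO)cc1OC
F4 | step 5 | 4-(bromomethyl)-2-methoxyphenyl pivalate | CC(C)(C)C(=O)Oc1ccc(CBr)cc1OC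
F5 | step 5 | (3S,4S)-4-[4-(benzyloxy)-2,3-dimethoxybenzyl]-3-[3-methoxy-4-(pivaloyloxy)benzyl]dihydrofuran-2(3H)-one | O=C1[C@@H](Cc2ccc(OC(=O)C(C)(C)C)c(OC)c2)[C@H](Cc2ccc(OCc3ccccc3)c(OC)c2OC)CO1
F6 | step 7 | (2S,3S)-2-[4-(benzyloxy)-2,3-dimethoxybenzyl]-3-(4-hydroxy-3-methoxybenzyl)butanedioic acid | OC(=O)[C@@H](Cc1ccc(O)c(OC)c1)[C@H](Cc1ccc(OCc2ccccc2)c(OC)c1OC)C(=O)O
F7 | step 7 | (1R,2S,3S)-7-(benzyloxy)-1-(4-hydroxy-3-methoxyphenyl)-5,6-dimethoxy-1,2,3,4-tetrahydronaphthalene-2,3-dicarboxylic acid | COc1cc([C@@H]2c3cc(OCc4ccccc4)c(OC)c(OC)c3C[C@H](C(=O)O)[C@H]2C(=O)O)ccc1O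
F8 | step 4 | 3-[3-methoxy-4-(pivaloyloxy)phenyl]propanoic acid | CC(C)(C)C(=O)Oc1ccc(CCC(=O)O)cc1OC
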